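**Plan**
- Retrosynthesis: cut the two vanillate C(=O)–O bonds at O4 and O5, then the ring bond C1–C6 (C-alkylation of an ester enolate), then C2–C3 (Barbier allylation). This leaves 2,3-O-isopropylidene-D-threitol (C3–C6), tert-butyl 2-(bromomethyl)acrylate (C1, C2, carboxyl) and vanillic acid.
- Forward: the chain is assembled first (C3–C6 from threitol, then C2–C3), then a temporary O1–Si–O3 ring is installed, then the only carbocycle is closed at C1–C6, then O4/O5 are esterified and everything is unmasked.
- Enabling feature: C1 is the α-carbon of the carboxyl group, and its hydroxyl is cis-1,3-diaxial to the C3 hydroxyl on the cyclohexane; both are free in the target. One silicon atom can therefore tie O1 and O3 into a six-membered 1,3,2-dioxasilinane, which becomes a 2,4-dioxa-3-silabicyclo[3.3.1]nonane on ring closure and leaves only O4 and O5 to acylate.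
- Stereochemistry: C4 and C5 come from the D-tartrate pool (threitol acetonide), C3 from Felkin–Anh anti addition to the α-alkoxy aldehyde, and C1 from the silylene tether.

Key step: step 6

Remark: ring atoms are numbered as in quinic acid (C1 bears OH and CO2H, C3 the free secondary OH, C4 and C5 the vanillates), the target being the 4,5-di-O-vanilloyl ester of (−)-quinic acid as the given descriptors encode; open-chain intermediates are named as heptonates whose C2–C7 become ring C1–C6.

Step 1
Reactants: 1 2,3-O-isopropylidene-D-threitol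
Product: 2 2,3-O-isopropylidene-1-O-tosyl-D-threitol
Conditions: TsCl (1.05 equiv), Ag2O (1.5 equiv), KI (0.2 equiv), CH2Cl2, 0 °C to rt
Reagents that add atoms: 4-methylbenzenesulfonyl chloride, Cc1ccc(cc1)S(=O)(=O)Cl
Why: Ag2O-promoted monosulfonylation of a symmetrical diol: the two CH2OH groups of C2-symmetric 1 are homotopic, so only mono- over bis-tosylation is needed and the two stereocentres (later C4 and C5) are untouched.

Step 2
Reactants: 2 2,3-O-isopropylidene-1-O-tosyl-D-threitol
Product: 3 2,3-O-isopropylidene-4-O-tosyl-D-threose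
Conditions: PhI(OAc)2 (1.2 equiv), TEMPO (0.1 equiv), CH2Cl2, rt
Reagents that add atoms: none
Why: Nitroxyl-catalysed oxidation of the primary alcohol stops at the aldehyde under non-basic conditions, so the α-alkoxy stereocentre should not epimerise and the tosylate and acetonide survive.

Step 3
Reactants: 3 2,3-O-isopropylidene-4-O-tosyl-D-threose; 4 tert-butyl 2-(bromomethyl)prop-2-enoate
Product: 6 tert-butyl 2,3-dideoxy-5,6-O-isopropylidene-2-methylidene-7-O-tosyl-D-lyxo-heptonate, via allylzinc bromide 5 (not isolated)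
Conditions: Zn dust (2 equiv), THF/sat. aq. NH4Cl (2:1), 0 °C to rt
Reagents that add atoms: none
Why: Zinc-mediated aqueous Barbier allylation: allylzinc bromide 5 adds to the aldehyde, and the new carbinol centre (later C3) should be set anti to the dioxolane oxygen by Felkin–Anh attack on the non-chelated α-alkoxy aldehyde, while the tosylate and tert-butyl ester are inert.

Step 4
Reactants: 6 tert-butyl 2,3-dideoxy-5,6-O-isopropylidene-2-methylidene-7-O-tosyl-D-lyxo-heptonate
Product: 8 tert-butyl (2RS)-3-deoxy-5,6-O-isopropylidene-7-O-tosyl-D-lyxo-heptonate, via keto ester 7 (not isolated)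
Conditions: O3, CH2Cl2/MeOH (1:1), −78 °C; then NaBH4 (1 equiv), −78 to −30 °C
Reagents that add atoms: ozone, [O-][O+]=O
Why: Ozonolysis of the 1,1-disubstituted acrylate gives α-keto ester 7, which borohydride added to the cold mixture reduces to the α-hydroxy ester; the new C-2 carbinol forms as both epimers, which is harmless because this centre is planarised in step 6.

Step 5
Reactants: 8 tert-butyl (2RS)-3-deoxy-5,6-O-isopropylidene-7-O-tosyl-D-lyxo-heptonate
Product: 9 tert-butyl (2RS)-3-deoxy-2,4-O-(di-tert-butylsilanediyl)-5,6-O-isopropylidene-7-O-tosyl-D-lyxo-heptonate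
Conditions: tBu2Si(OTf)2 (1.1 equiv), 2,6-lutidine (3 equiv), CH2Cl2, 0 °C
Reagents that add atoms: di-tert-butylsilyl bis(trifluoromethanesulfonate), CC(C)(C)[Si](OS(=O)(=O)C(F)(F)F)(OS(=O)(=O)C(F)(F)F)C(C)(C)C
Why: Silylene protection of a 1,3-diol with the bis-triflate closes the six-membered 1,3,2-dioxasilinane that ties O-2 and O-4 (later O1 and O3) together without touching a stereocentre.

Step 6
Reactants: 9 tert-butyl (2RS)-3-deoxy-2,4-O-(di-tert-butylsilanediyl)-5,6-O-isopropylidene-7-O-tosyl-D-lyxo-heptonate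
Product: 11 tert-butyl 1,3-O-(di-tert-butylsilanediyl)-4,5-O-isopropylidene-(−)-quinate, via potassium enolate 10 (not isolated)
Conditions: KN(SiMe3)2 (1.2 equiv), THF (0.01 M), −78 °C to 0 °C
Reagents that add atoms: none
Why: KN(SiMe3)2 removes the proton α to the tert-butyl ester to give potassium enolate 10, exocyclic to the dioxasilinane, whose α-carbon (C1) displaces the primary tosylate at C6 by SN2. The closest known reaction type is the intramolecular alkylation of α-alkoxy and α-silyloxy ester enolates by primary sulfonates, including closures that leave the ester on a bridgehead of a bicyclo[3.3.1] or bicyclo[2.2.2] skeleton. The cyclohexane ring closes in the 6-(enolexo)-exo-tet mode. The new quaternary stereocentre C1 is controlled by the silylene ring: an O–Si–O bridge can only span cis-1,3-diaxial positions of the forming chair, so O1 must end cis to O3 with the ester equatorial, whichever C-2 epimer of 9 is used, while C3, C4 and C5 are carried in unchanged. The step needs C- over O-alkylation, substitution over elimination and ring closure over intermolecular reaction: O-alkylation would require an eight-membered ring, the enolate has no β-leaving group (C2 is CH2), the electrophile is a primary sulfonate, the trans-acetonide holds C3 and C6 gauche, and high dilution is used.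

Step 7
Reactants: 11 tert-butyl 1,3-O-(di-tert-butylsilanediyl)-4,5-O-isopropylidene-(−)-quinate
Product: 12 tert-butyl 1,3-O-(di-tert-butylsilanediyl)-(−)-quinate
Conditions: AcOH/H2O (4:1), 40 °C
Reagents that add atoms: none
Why: Acid hydrolysis of the acetonide: the strained trans-fused dioxolane on the cyclohexane should open far faster than the hindered di-tert-butylsilylene or the tert-butyl ester, unmasking only O4–H and O5–H.

Step 8
Reactants: 13 vanillic acid
Product: 15 4-[(tert-butyldimethylsilyl)oxy]-3-methoxybenzoic acid, via bis-silyl derivative 14 (not isolated)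
Conditions: tBuMe2SiCl (2.5 equiv), imidazole (5 equiv), DMF, rt; then AcOH/THF/H2O (3:1:1), rt
Reagents that add atoms: tert-butyl(chloro)dimethylsilane, CC(C)(C)[Si](C)(C)Cl
Why: Silylation of phenol and carboxylic acid followed by selective hydrolysis of the labile silyl ester gives the phenol-protected acid, with no stereocentre involved.

Step 9
Reactants: 12 tert-butyl 1,3-O-(di-tert-butylsilanediyl)-(−)-quinate; 15 4-[(tert-butyldimethylsilyl)oxy]-3-methoxybenzoic acid (3 equiv)
Product: 16 tert-butyl 4,5-bis-O-{4-[(tert-butyldimethylsilyl)oxy]-3-methoxybenzoyl}-1,3-O-(di-tert-butylsilanediyl)-(−)-quinate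
Conditions: DCC (3 equiv), DMAP (1 equiv), CH2Cl2, rt
Reagents that add atoms: none
Why: Steglich esterification: the only free hydroxyls of 12 are the trans-diequatorial O4–H and O5–H, so both are aroylated with retention while O1 and O3 stay locked in the silylene.

Step 10
Reactants: 16 tert-butyl 4,5-bis-O-{4-[(tert-butyldimethylsilyl)oxy]-3-methoxybenzoyl}-1,3-O-(di-tert-butylsilanediyl)-(−)-quinate
Product: 17 4,5-bis-O-{4-[(tert-butyldimethylsilyl)oxy]-3-methoxybenzoyl}-1,3-O-(di-tert-butylsilanediyl)-(−)-quinic acid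
Conditions: CF3CO2H/CH2Cl2 (1:1), 0 °C to rt
Reagents that add atoms: none
Why: Acidolysis of the tert-butyl ester (alkyl–oxygen cleavage through the tert-butyl cation) frees the acid while O3 is still masked, so no acyl migration is possible and the aryl esters and silyl groups should survive.

Step 11
Reactants: 17 4,5-bis-O-{4-[(tert-butyldimethylsilyl)oxy]-3-methoxybenzoyl}-1,3-O-(di-tert-butylsilanediyl)-(−)-quinic acid
Product: 18 burkinabin C
Conditions: HF·pyridine, pyridine, THF, 0 °C to rt
Reagents that add atoms: none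
Why: Fluoride-driven Si–O cleavage removes the bridging silylene and both aryl silyl ethers under mildly acidic conditions that should leave the aryl esters in place, with no stereocentre affected.

**Compound list**
1 | 2,3-O-isopropylidene-D-threitol, (4R,5R)-2,2-dimethyl-1,3-dioxolane-4,5-dimethanol | OC[C@H]1OC(C)(C)O[C@@H]1CO | starting material
2 | 2,3-O-isopropylidene-1-O-tosyl-D-threitol | Cc1ccc(cc1)S(=O)(=O)OC[C@H]1OC(C)(C)O[C@@H]1CO | intermediate
3 | 2,3-O-isopropylidene-4-O-tosyl-D-threose | Cc1ccc(cc1)S(=O)(=O)OC[C@H]1OC(C)(C)O[C@@H]1C=O | intermediate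
4 | tert-butyl 2-(bromomethyl)prop-2-enoate | C=C(CBr)C(=O)OC(C)(C)C | starting material
5 | tert-butyl 2-[(bromozincio)methyl]prop-2-enoate (allylzinc bromide, formed in situ) | C=C(C[Zn]Br)C(=O)OC(C)(C)C | intermediate
6 | tert-butyl 2,3-dideoxy-5,6-O-isopropylidene-2-methylidene-7-O-tosyl-D-lyxo-heptonate (4R carbinol; dioxolane 4R,5R) | Cc1ccc(cc1)S(=O)(=O)OC[C@H]1OC(C)(C)O[C@@H]1[C@H](O)CC(=C)C(=O)OC(C)(C)C | intermediate
7 | tert-butyl 3-deoxy-5,6-O-isopropylidene-7-O-tosyl-D-lyxo-hept-2-ulosonate (open-chain keto ester, formed in situ) | Cc1ccc(cc1)S(=O)(=O)OC[C@H]1OC(C)(C)O[C@@H]1[C@H](O)CC(=O)C(=O)OC(C)(C)C | intermediate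
8 | tert-butyl (2RS)-3-deoxy-5,6-O-isopropylidene-7-O-tosyl-D-lyxo-heptonate (both C-2 epimers) | Cc1ccc(cc1)S(=O)(=O)OC[C@H]1OC(C)(C)O[C@@H]1[C@H](O)CC(O)C(=O)OC(C)(C)C | intermediate
9 | tert-butyl (2RS)-3-deoxy-2,4-O-(di-tert-butylsilanediyl)-5,6-O-isopropylidene-7-O-tosyl-D-lyxo-heptonate | Cc1ccc(cc1)S(=O)(=O)OC[C@H]1OC(C)(C)O[C@@H]1[C@H]2CC(C(=O)OC(C)(C)C)O[Si](C(C)(C)C)(C(C)(C)C)O2 | intermediate
10 | potassium enolate of 9 (formed in situ) | Cc1ccc(cc1)S(=O)(=O)OC[C@H]1OC(C)(C)O[C@@H]1[C@H]2CC(=C([O-])OC(C)(C)C)O[Si](C(C)(C)C)(C(C)(C)C)O2.[K+] | intermediate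
11 | tert-butyl 1,3-O-(di-tert-butylsilanediyl)-4,5-O-isopropylidene-(−)-quinate | C1[C@H]2OC(C)(C)O[C@@H]2[C@H]3C[C@]1(C(=O)OC(C)(C)C)O[Si](C(C)(C)C)(C(C)(C)C)O3 | intermediate
12 | tert-butyl 1,3-O-(di-tert-butylsilanediyl)-(−)-quinate | C1[C@@H](O)[C@H](O)[C@H]2C[C@]1(C(=O)OC(C)(C)C)O[Si](C(C)(C)C)(C(C)(C)C)O2 | intermediate
13 | vanillic acid (4-hydroxy-3-methoxybenzoic acid) | COc1cc(ccc1O)C(=O)O | starting material
14 | tert-butyldimethylsilyl 4-[(tert-butyldimethylsilyl)oxy]-3-methoxybenzoate (formed in situ) | COc1cc(ccc1O[Si](C)(C)C(C)(C)C)C(=O)O[Si](C)(C)C(C)(C)C | intermediate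
15 | 4-[(tert-butyldimethylsilyl)oxy]-3-methoxybenzoic acid | COc1cc(ccc1O[Si](C)(C)C(C)(C)C)C(=O)O | intermediate
16 | tert-butyl 4,5-bis-O-{4-[(tert-butyldimethylsilyl)oxy]-3-methoxybenzoyl}-1,3-O-(di-tert-butylsilanediyl)-(−)-quinate | C1[C@@H](OC(=O)c3ccc(O[Si](C)(C)C(C)(C)C)c(OC)c3)[C@H](OC(=O)c3ccc(O[Si](C)(C)C(C)(C)C)c(OC)c3)[C@H]2C[C@]1(C(=O)OC(C)(C)C)O[Si](C(C)(C)C)(C(C)(C)C)O2 | intermediate
17 | 4,5-bis-O-{4-[(tert-butyldimethylsilyl)oxy]-3-methoxybenzoyl}-1,3-O-(di-tert-butylsilanediyl)-(−)-quinic acid | C1[C@@H](OC(=O)c3ccc(O[Si](C)(C)C(C)(C)C)c(OC)c3)[C@H](OC(=O)c3ccc(O[Si](C)(C)C(C)(C)C)c(OC)c3)[C@H]2C[C@]1(C(=O)O)O[Si](C(C)(C)C)(C(C)(C)C)O2 | intermediate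
18 | burkinabin C, 4,5-di-O-vanilloyl-(−)-quinic acid | COc1cc(C(=O)O[C@@H]2[C@H](O)C[C@@](O)(C(=O)O)C[C@H]2OC(=O)c2ccc(O)c(OC)c2)ccc1O | target

**Step count and risks**
Total: 11 steps. Longest linear sequence: 10 steps (steps 1–7 and 9–11 from 1; step 8 is a side branch).

Most likely to fail:

1. Step 6 (key step). The bridged transition state may be too strained (inward tert-butyl group on silicon above the forming ring), or SN2 at the β-alkoxy primary tosylate too slow, so that the enolate is lost to elimination or intermolecular alkylation. Fallback, from 6 and back at 11: the polarity of the same bond is reversed and C1 is set under thermodynamic control. Displacement of the tosylate of 6 with NaNO2 (phloroglucinol, DMSO; Kornblum reaction) gives tert-butyl 2,3,7-trideoxy-5,6-O-isopropylidene-2-methylidene-7-nitro-D-lyxo-heptonate F1. Ozonolysis with Me2S work-up gives the nitro keto ester F2. Et3N in CH2Cl2 then closes C1–C6 by intramolecular nitro-aldol (Henry) addition of the C6 nitronate to the C1 ketone; this reversible 6-exo-trig closure should settle on the isomer with the ester equatorial and the C1 hydroxyl axial and hydrogen-bonded to the axial C3 hydroxyl, tert-butyl 4,5-O-isopropylidene-6-nitroquinate F3. Bu3SnH/AIBN (toluene, 110 °C) removes the nitro group to give tert-butyl 4,5-O-isopropylidene-(−)-quinate F4, and tBu2Si(OTf)2/2,6-lutidine bridges its cis-1,3-diol to return to 11.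

2. Step 3. Facial selectivity may be poor if zinc chelates the α-alkoxy aldehyde, eroding the anti preference at C3. Fallback, from 3 and back at 7: the allylmetal addition is replaced by an open-transition-state Mukaiyama aldol. tert-Butyl pyruvate is converted (Me3SiCl, Et3N) into tert-butyl 2-[(trimethylsilyl)oxy]prop-2-enoate F5, which adds to 3 with BF3·OEt2 in CH2Cl2 at −78 °C (monodentate Lewis acid, Felkin–Anh control) to give keto ester 7 directly. Compound 7 is then reduced with NaBH4 as in the second stage of step 4.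

3. Step 4. The basic methanolic borohydride medium may over-reduce the α-hydroxy ester, or cause β-elimination or retro-aldol cleavage of the β-hydroxy α-keto ester. Fallback, from 6 and back at 8: the ozonide is quenched with Me2S, keto ester 7 is isolated, and it is reduced with Me4NBH(OAc)3 in MeCN/AcOH at −20 °C, a hydroxyl-directed, acid-buffered hydride delivery that leaves esters alone. No new compound is made.

**Further compounds**
F1 | step 6 | tert-butyl 2,3,7-trideoxy-5,6-O-isopropylidene-2-methylidene-7-nitro-D-lyxo-heptonate | [O-][N+](=O)C[C@H]1OC(C)(C)O[C@@H]1[C@H](O)CC(=C)C(=O)OC(C)(C)C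
F2 | step 6 | tert-butyl 3,7-dideoxy-5,6-O-isopropylidene-7-nitro-D-lyxo-hept-2-ulosonate | [O-][N+](=O)C[C@H]1OC(C)(C)O[C@@H]1[C@H](O)CC(=O)C(=O)OC(C)(C)C
F3 | step 6 | tert-butyl 4,5-O-isopropylidene-6-nitroquinate (C6 epimers) | [O-][N+](=O)C1[C@H]2OC(C)(C)O[C@@H]2[C@H](O)C[C@@]1(O)C(=O)OC(C)(C)C
F4 | step 6 | tert-butyl 4,5-O-isopropylidene-(−)-quinate | C1[C@H]2OC(C)(C)O[C@@H]2[C@H](O)C[C@@]1(O)C(=O)OC(C)(C)C
F5 | step 3 | tert-butyl 2-[(trimethylsilyl)oxy]prop-2-enoate | C=C(O[Si](C)(C)C)C(=O)OC(C)(C)C
F0 | step 4 | none | none
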